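(The data are simulated from invented constants.)

Neither earlier run can be read at 50 °C: ash stood at 5 °C and cedar at 38 °C, so a rate for the hot flasks has to be reckoned.

| flask | starting material | partner | second substrate | temperature | remark | time |
|---|---|---|---|---|---|---|
| ash | 49 mM | 58.8 mM | 12 mM | 5 °C | run made earlier |  |
| cedar | 49 mM | 58.8 mM | 49 mM | 38 °C | run made earlier |  |
| south | 49 mM | 58.8 mM | 24.5 mM |  | at −10 °C until 50 s, from then on at 50 °C | 3.0 min |
| north | 49 mM | 58.8 mM | 24.5 mM | 50 °C |  | 3.0 min |
| south-east | 49 mM | 58.8 mM | 24.5 mM | −10 °C |  | 3.0 min |
| east | 49 mM | 58.8 mM | 24.5 mM | 20 °C |  | 3.0 min |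

- ash (time / min: target / %, starting material / %): 1.50: 0.9, 100.0; 5.00: 0.3, 99.4; 8.00: 1.0, 99.2; 12.0: 0.4, 99.2; 20.0: 1.4, 97.8; 25.0: 2.0, 97.0; 30.0: 2.6, 96.3
- cedar (time / min: target / %, starting material / %): 0.833: 1.6, 97.4; 1.50: 3.7, 95.2; 2.50: 5.0, 90.3; 4.00: 7.9, 85.8; 5.00: 9.9, 82.4

(readings scatter by 0.5 percentage points)

- the analysis behind the earlier runs scatters by 0.5 percentage points, standard deviation
- steps under discussion: second substrate + partner -> second product; starting material + second substrate -> cross product; partner <-> dormant form; starting material + partner -> target; target -> over-reaction product

- which flask leads in amount of target, in percent of the starting material charged ("all alike" within 1.5 percentage points) (south / north / south-east / east / all alike)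
- how much target is there at the end, in percent of the starting material charged: south
- how much target is there at the end, in percent of the starting material charged: north
- how much target is there at the end, in percent of the starting material charged: south-east
- how much target is there at the end, in percent of the starting material charged: east

We divide the last target reading of each run by its time, which gives 8.67 × 10⁻⁴ min⁻¹ in ash and 0.0198 min⁻¹ in cedar. Partner's charge is the same in both runs, but at 1.20 times the starting material's it is no large excess, so treating it as constant, as we do here, is a rough assumption of ours. The two rates give an activation energy of 68.2 kJ mol⁻¹, and so 0.0527 min⁻¹ at 50 °C.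

We carry one quantity, the target half-life: the time in which target formation at that rate would halve the starting material, here 13.1 min. A flask's count is its time at each temperature divided by the half-life there, summed, and our target share is one minus two to the power of minus the count.

In the first instants south is at −10 °C, where the half-life is 4300 min, so its 50 s there add a count of 1.94 × 10⁻⁴. North meanwhile is already running. At the middle, 1.50 min, north's count is 0.114 and south's 0.0509. At the end north stands at 0.228, or 14.6% target, and south at 0.165, or 10.8%. South-east, counting 6.98 × 10⁻⁴, gets 0.0484%. East, with a half-life of 177 min, gets 1.17%. What may matter by then is partner, which no reading shows.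

Ash's last reading carries a scatter of 19.2% of itself. That moves the half-life, but north's count over south's stays near 1.38 whatever the half-life at 50 °C is, because both flasks end hot and the cold stretch adds so little. Our gap of 3.8 percentage points stands above the margin.

The forecast names north as leader, with 14% there, 10.5% in south, 0.1% in south-east and 1.2% in east, noting that “South has only about 2.2 hot minutes”. Our north and south stand above its figures, by 0.60 points and 0.30 points.

The flasks give 15.1% in north, 11.8% in south, 0.0431% in south-east and 1.28% in east; north leads.

    second substrate + partner → second product (k = 0.770 M⁻¹ min⁻¹, Ea = 54.0 kJ mol⁻¹)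
    starting material + second substrate → cross product (k = 0.790 M⁻¹ min⁻¹, Ea = 55.0 kJ mol⁻¹)
    partner ⇌ dormant form (K = 0.270, k = 0.140 min⁻¹, Ea = 97.0 kJ mol⁻¹, ΔH = −10.0 kJ mol⁻¹)
    starting material + partner → target (k = 1.20 M⁻¹ min⁻¹, Ea = 73.0 kJ mol⁻¹)
    target → over-reaction product (k = 3.00 × 10⁻⁴ min⁻¹, Ea = 112 kJ mol⁻¹)
    (constants at 50 °C)

North has not come to rest at 3.00 min: its count stands at 0.228, and 80% of its starting material is still there. The same half-life applied to north read at 8.0 min gives a count of 0.611 and 34.5% target, where that flask holds 29.6%. Ten times the time still changes much: north reaches 54.8% and south 54.3%, now 0.5 points apart, while south-east reaches 0.427%. At 30.0 min north still holds 27.8% of its starting material.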